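## Retrosynthetic overview

1. Feature: in ring C, C4 is a one-carbon carbonyl bridge. It is bonded only to C4a of ring A and to C3, and C3=C2 carries both O1 and ring B. C4 is therefore traced back to carbon monoxide, and ring C is cut at C4a–C4, C4–C3 and O1–C2 into a ring A 2-iodophenol, CO and a ring B arylacetylene.
2. The C3 hydroxyl is left out of the annulation and added afterwards by C3–H lithiation, borylation and oxidation. O7, O4' and the side-chain oxygen travel as silyl ethers and are released together by fluoride in the last step.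
3. Ring A iodophenol: made from 3-hydroxy-4,5-dimethoxybenzaldehyde. O7 is silylated first, the formyl group is exchanged for the future O1 by Baeyer–Villiger oxidation, and iodine is placed between O1 and the C5 methoxy group by directed lithiation of the MOM ether.
4. Ring B alkyne: made from 4-bromo-2-iodophenol. The C–I bond takes the side chain by B-alkyl Suzuki coupling with an alkene made from the (R)-Roche ester, which is the only source of the C3'' stereocentre. The C–Br bond then takes the ethynyl group.
5. Ring order: rings A and B are bought as benzene rings, and ring C is the only ring built.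

Key step: step 13

Assumption: 3-hydroxy-4,5-dimethoxybenzaldehyde, 4-bromo-2-iodophenol, enantiopure (R)-Roche ester and carbon monoxide are taken as purchasable. The descriptor change from R (ester) to S (side chain) comes only from a change in CIP ranking, and no bond at the stereocentre is ever broken.

## Route

Step 1
Reactants: 1 3-hydroxy-4,5-dimethoxybenzaldehyde
Product: 2 3,4-dimethoxy-5-(triisopropylsilyloxy)benzaldehyde
Conditions: TIPSCl, imidazole, DMF, rt
Reagents that add atoms: triisopropylsilyl chloride (TIPSCl), CC(C)[Si](Cl)(C(C)C)C(C)C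
Why: Imidazole-promoted silylation of the only free phenol marks the future O7 with a bulky group that tolerates organolithium reagents and dilute acid and that shields its own ortho positions.

Step 2
Reactants: 2 3,4-dimethoxy-5-(triisopropylsilyloxy)benzaldehyde
Product: 4 3,4-dimethoxy-5-(triisopropylsilyloxy)phenol, via aryl formate 3 (not isolated)
Conditions: mCPBA, CH2Cl2, 0 °C → rt; crude 3, Et3N (0.2 equiv), MeOH, rt
Reagents that add atoms: mCPBA, O=C(OO)c1cccc(Cl)c1
Why: In this Baeyer–Villiger (Dakin-type) oxidation the electron-rich aryl group with its para methoxy substituent migrates to oxygen, and amine-catalysed methanolysis of the activated formate frees the phenol that becomes O1 without touching the aryl TIPS ether.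

Step 3
Reactants: 4 3,4-dimethoxy-5-(triisopropylsilyloxy)phenol
Product: 5 [2,3-dimethoxy-5-(methoxymethoxy)phenoxy]triisopropylsilane
Conditions: MOMCl, i-Pr2NEt, CH2Cl2, 0 °C → rt
Reagents that add atoms: chloromethyl methyl ether (MOMCl), COCCl
Why: O-alkylation of the phenol gives an acetal ether that is a strong coordinating director for the lithiation that follows.

Step 4
Reactants: 5 [2,3-dimethoxy-5-(methoxymethoxy)phenoxy]triisopropylsilane
Product: 7 [4-iodo-2,3-dimethoxy-5-(methoxymethoxy)phenoxy]triisopropylsilane, via aryllithium 6 (not isolated)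
Conditions: n-BuLi, THF, −78 → 0 °C; I2, THF, −78 °C → rt
Reagents that add atoms: iodine, II; n-BuLi, [Li]CCCC (lithium of 6 only)
Why: Directed ortho-metalation should occur at the C–H flanked by OMOM and OMe, where two coordinating groups cooperate, and not at the other ortho site, which is blocked by the bulky non-coordinating OTIPS group, and iodine then traps 6.

Step 5
Reactants: 7 [4-iodo-2,3-dimethoxy-5-(methoxymethoxy)phenoxy]triisopropylsilane
Product: 8 2-iodo-3,4-dimethoxy-5-(triisopropylsilyloxy)phenol
Conditions: HCl (1.25 M in MeOH), THF, rt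
Reagents that add atoms: none
Why: Acid-catalysed acetal exchange with methanol removes the phenolic MOM group under dilute, cool conditions that the far more acid-stable aryl TIPS ether and the C–I bond should survive.

Step 6
Reactants: 9 methyl (2R)-3-hydroxy-2-methylpropanoate (Roche ester)
Product: 10 methyl (2R)-3-(tert-butyldimethylsilyloxy)-2-methylpropanoate
Conditions: TBSCl, imidazole, CH2Cl2, 0 °C → rt
Reagents that add atoms: tert-butyldimethylsilyl chloride (TBSCl), CC(C)(C)[Si](C)(C)Cl
Why: Standard silylation of the primary alcohol, which becomes the terminal CH2OH of the target, does not involve the stereocentre.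

Step 7
Reactants: 10 methyl (2R)-3-(tert-butyldimethylsilyloxy)-2-methylpropanoate
Product: 11 (2R)-3-(tert-butyldimethylsilyloxy)-2-methylpropanal
Conditions: i-Bu2AlH (1.05 equiv), CH2Cl2, −78 °C; aq. potassium sodium tartrate
Reagents that add atoms: none
Why: Partial ester reduction with one equivalent of i-Bu2AlH at −78 °C stops at the aldehyde level, and a cold near-neutral work-up with immediate use keeps the alpha stereocentre intact.

Step 8
Reactants: 11 (2R)-3-(tert-butyldimethylsilyloxy)-2-methylpropanal
Product: 12 tert-butyl(dimethyl){[(2S)-2-methylbut-3-en-1-yl]oxy}silane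
Conditions: Ph3PCH3Br, n-BuLi, THF, 0 °C; then 11, −78 °C → rt
Reagents that add atoms: methyltriphenylphosphonium bromide, C[P+](c1ccccc1)(c1ccccc1)c1ccccc1.[Br-]
Why: Wittig methylenation by the reactive non-stabilised ylide should be faster than enolisation at low temperature, so the configuration bought with 9 passes unchanged into the alkene.

Step 9
Reactants: 13 4-bromo-2-iodophenol
Product: 14 (4-bromo-2-iodophenoxy)triisopropylsilane
Conditions: TIPSCl, imidazole, DMF, rt → 40 °C
Reagents that add atoms: triisopropylsilyl chloride (TIPSCl), CC(C)[Si](Cl)(C(C)C)C(C)C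
Why: Standard phenol silylation masks the future O4' with the same fluoride-labile group that is used at O7.

Step 10
Reactants: 12 tert-butyl(dimethyl){[(2S)-2-methylbut-3-en-1-yl]oxy}silane; 14 (4-bromo-2-iodophenoxy)triisopropylsilane
Product: 16 [4-bromo-2-[(3S)-4-(tert-butyldimethylsilyloxy)-3-methylbutyl]phenoxy]triisopropylsilane, via B-alkyl-9-BBN 15 (not isolated)
Conditions: 9-BBN-H, THF, 0 °C → rt; then 14, PdCl2(dppf) (5 mol %), aq. K3PO4, DMF, rt → 40 °C
Reagents that add atoms: 9-BBN-H, B1C2CCCC1CCC2 (boron bicycle of 15 only)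
Why: Anti-Markovnikov hydroboration followed by B-alkyl Suzuki–Miyaura coupling joins C1'' to C3', because zerovalent palladium inserts into C–I much faster than into C–Br near room temperature, and neither the bromide nor the stereocentre is touched.

Step 11
Reactants: 16 [4-bromo-2-[(3S)-4-(tert-butyldimethylsilyloxy)-3-methylbutyl]phenoxy]triisopropylsilane
Product: 17 [2-[(3S)-4-(tert-butyldimethylsilyloxy)-3-methylbutyl]-4-[(trimethylsilyl)ethynyl]phenoxy]triisopropylsilane
Conditions: HC≡CSiMe3, PdCl2(PhCN)2 (3 mol %), P(t-Bu)3 (6 mol %), CuI (2 mol %), i-Pr2NH, dioxane, rt → 40 °C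
Reagents that add atoms: ethynyltrimethylsilane, C#C[Si](C)(C)C
Why: This is a Sonogashira coupling in which the bulky electron-rich phosphine allows oxidative addition into the electron-rich aryl bromide under mild conditions that all three silyl groups tolerate.

Step 12
Reactants: 17 [2-[(3S)-4-(tert-butyldimethylsilyloxy)-3-methylbutyl]-4-[(trimethylsilyl)ethynyl]phenoxy]triisopropylsilane
Product: 18 [2-[(3S)-4-(tert-butyldimethylsilyloxy)-3-methylbutyl]-4-ethynylphenoxy]triisopropylsilane
Conditions: K2CO3 (0.2 equiv), MeOH/THF, 0 °C → rt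
Reagents that add atoms: none
Why: Methoxide-mediated protodesilylation cleaves the unhindered C(sp)–SiMe3 bond much faster than the hindered aryl O–TIPS bond, which is further shielded by its ortho alkyl chain, or the alkyl O–TBS bond.

Step 13
Reactants: 8 2-iodo-3,4-dimethoxy-5-(triisopropylsilyloxy)phenol; 18 [2-[(3S)-4-(tert-butyldimethylsilyloxy)-3-methylbutyl]-4-ethynylphenoxy]triisopropylsilane; 19 carbon monoxide
Product: 22 tris-silyl flavone 2-[3-[(3S)-4-(tert-butyldimethylsilyloxy)-3-methylbutyl]-4-(triisopropylsilyloxy)phenyl]-5,6-dimethoxy-7-(triisopropylsilyloxy)-4H-chromen-4-one, via hydroxyaryl ynone 20 (not isolated), via diethylamino enone 21 (not isolated)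
Conditions: PdCl2(PPh3)2 (5 mol %), CO (10 bar), Et2NH, 80 °C, autoclave
Reagents that add atoms: carbon monoxide 19, [C-]#[O+]; diethylamine, CCNCC (amino group of 21 only)
Why: The divalent palladium precatalyst is reduced in the amine/CO medium to zerovalent palladium, which inserts into the C–I bond of 8, takes up CO to give the aroylpalladium iodide (C4a–C4), and after amine-assisted transfer of the alkynyl group of 18 releases ynone 20 by reductive elimination (C4–C3). This is the known carbonylative Sonogashira coupling of 2-iodophenols with terminal alkynes with in situ cyclisation to flavones. Et2NH adds reversibly to the ynone beta-carbon to give the push–pull enone 21, and the neighbouring phenol oxygen replaces the amine at that carbon by addition–elimination, so ring C closes through O1–C2 in a formal 6-endo-dig mode (6-endo-trig on 21). No stereocentre is formed, and the remote C3'' centre takes no part. CO insertion must outrun direct alkynylation and 6-endo closure must outrun the 5-exo (aurone) mode: copper-free conditions, CO pressure and the electron-rich, doubly ortho-substituted aryl–palladium bond, which inserts CO readily, serve the first need, and the secondary amine, which makes C2 the only electrophilic carbon left, serves the second. The ring A pattern is fixed beforehand, because iodine sits between the free O1–H and the C5 methoxy group while O7 is masked as its TIPS ether.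

Step 14
Reactants: 22 tris-silyl flavone
Product: 25 tris-silyl flavonol 2-[3-[(3S)-4-(tert-butyldimethylsilyloxy)-3-methylbutyl]-4-(triisopropylsilyloxy)phenyl]-3-hydroxy-5,6-dimethoxy-7-(triisopropylsilyloxy)-4H-chromen-4-one, via 3-lithioflavone 23 (not isolated), via lithium trimethoxyborate 24 (not isolated)
Conditions: LDA (LiN(i-Pr)2, 1.5 equiv), THF, −78 °C; B(OMe)3, −78 → 0 °C; AcOH, 30 % aq. H2O2, 0 °C → rt
Reagents that add atoms: hydrogen peroxide, OO; trimethyl borate, COB(OC)OC (boron of 24 only); LDA, [Li]N(C(C)C)C(C)C (lithium of 23 only)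
Why: This is the known C3 lithiation of flavones, in which the C3–H next to the lithium-binding carbonyl oxygen is the most acidic site of fully protected 22, followed by borate trapping and oxidative boron-to-oxygen 1,2-migration under acetic acid buffering, so that no basic peroxide can open ring C or strip the aryl silyl ethers.

Step 15
Reactants: 25 tris-silyl flavonol
Product: 26 target, 3,7-dihydroxy-2-[4-hydroxy-3-[(3S)-4-hydroxy-3-methylbutyl]phenyl]-5,6-dimethoxy-4H-chromen-4-one
Conditions: Bu4NF (4 equiv), AcOH (4 equiv), THF, 0 °C → rt, under argon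
Reagents that add atoms: none
Why: Fluoride cleaves all three Si–O bonds in one operation, the acetic acid buffer keeps the air-sensitive polyphenol out of strongly basic medium, and the stereocentre is not involved.

## Compound list

1 | 3-hydroxy-4,5-dimethoxybenzaldehyde | COc1cc(C=O)cc(O)c1OC | starting material
2 | 3,4-dimethoxy-5-(triisopropylsilyloxy)benzaldehyde | COc1cc(C=O)cc(O[Si](C(C)C)(C(C)C)C(C)C)c1OC | intermediate
3 | 3,4-dimethoxy-5-(triisopropylsilyloxy)phenyl formate (formed in the flask) | COc1cc(OC=O)cc(O[Si](C(C)C)(C(C)C)C(C)C)c1OC | intermediate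
4 | 3,4-dimethoxy-5-(triisopropylsilyloxy)phenol | COc1cc(O)cc(O[Si](C(C)C)(C(C)C)C(C)C)c1OC | intermediate
5 | [2,3-dimethoxy-5-(methoxymethoxy)phenoxy]triisopropylsilane | COCOc1cc(OC)c(OC)c(O[Si](C(C)C)(C(C)C)C(C)C)c1 | intermediate
6 | [2,3-dimethoxy-6-(methoxymethoxy)-4-(triisopropylsilyloxy)phenyl]lithium (formed in the flask) | COCOc1cc(O[Si](C(C)C)(C(C)C)C(C)C)c(OC)c(OC)c1[Li] | intermediate
7 | [4-iodo-2,3-dimethoxy-5-(methoxymethoxy)phenoxy]triisopropylsilane | COCOc1cc(O[Si](C(C)C)(C(C)C)C(C)C)c(OC)c(OC)c1I | intermediate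
8 | 2-iodo-3,4-dimethoxy-5-(triisopropylsilyloxy)phenol | COc1c(O[Si](C(C)C)(C(C)C)C(C)C)cc(O)c(I)c1OC | intermediate
9 | methyl (2R)-3-hydroxy-2-methylpropanoate (Roche ester) | COC(=O)[C@H](C)CO | starting material
10 | methyl (2R)-3-(tert-butyldimethylsilyloxy)-2-methylpropanoate | COC(=O)[C@H](C)CO[Si](C)(C)C(C)(C)C | intermediate
11 | (2R)-3-(tert-butyldimethylsilyloxy)-2-methylpropanal | O=C[C@H](C)CO[Si](C)(C)C(C)(C)C | intermediate
12 | tert-butyl(dimethyl){[(2S)-2-methylbut-3-en-1-yl]oxy}silane | C=C[C@H](C)CO[Si](C)(C)C(C)(C)C | intermediate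
13 | 4-bromo-2-iodophenol | Oc1ccc(Br)cc1I | starting material
14 | (4-bromo-2-iodophenoxy)triisopropylsilane | CC(C)[Si](Oc1ccc(Br)cc1I)(C(C)C)C(C)C | intermediate
15 | 9-[(3S)-4-(tert-butyldimethylsilyloxy)-3-methylbutyl]-9-borabicyclo[3.3.1]nonane (formed in the flask) | C1CC2CCCC(C1)B2CC[C@H](C)CO[Si](C)(C)C(C)(C)C | intermediate
16 | [4-bromo-2-[(3S)-4-(tert-butyldimethylsilyloxy)-3-methylbutyl]phenoxy]triisopropylsilane | Brc1ccc(O[Si](C(C)C)(C(C)C)C(C)C)c(CC[C@H](C)CO[Si](C)(C)C(C)(C)C)c1 | intermediate
17 | [2-[(3S)-4-(tert-butyldimethylsilyloxy)-3-methylbutyl]-4-[(trimethylsilyl)ethynyl]phenoxy]triisopropylsilane | C[Si](C)(C)C#Cc1ccc(O[Si](C(C)C)(C(C)C)C(C)C)c(CC[C@H](C)CO[Si](C)(C)C(C)(C)C)c1 | intermediate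
18 | [2-[(3S)-4-(tert-butyldimethylsilyloxy)-3-methylbutyl]-4-ethynylphenoxy]triisopropylsilane | C#Cc1ccc(O[Si](C(C)C)(C(C)C)C(C)C)c(CC[C@H](C)CO[Si](C)(C)C(C)(C)C)c1 | intermediate
19 | carbon monoxide | [C-]#[O+] | starting material
20 | 1-[6-hydroxy-2,3-dimethoxy-4-(triisopropylsilyloxy)phenyl]-3-[3-[(3S)-4-(tert-butyldimethylsilyloxy)-3-methylbutyl]-4-(triisopropylsilyloxy)phenyl]prop-2-yn-1-one (formed in the flask) | COc1c(O[Si](C(C)C)(C(C)C)C(C)C)cc(O)c(C(=O)C#Cc2ccc(O[Si](C(C)C)(C(C)C)C(C)C)c(CC[C@H](C)CO[Si](C)(C)C(C)(C)C)c2)c1OC | intermediate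
21 | (E)-3-(diethylamino) enone from addition of Et2NH to 20, a freely equilibrating push–pull alkene (formed in the flask) | COc1c(O[Si](C(C)C)(C(C)C)C(C)C)cc(O)c(C(=O)/C=C(\c2ccc(O[Si](C(C)C)(C(C)C)C(C)C)c(CC[C@H](C)CO[Si](C)(C)C(C)(C)C)c2)N(CC)CC)c1OC | intermediate
22 | 2-[3-[(3S)-4-(tert-butyldimethylsilyloxy)-3-methylbutyl]-4-(triisopropylsilyloxy)phenyl]-5,6-dimethoxy-7-(triisopropylsilyloxy)-4H-chromen-4-one | COc1c(O[Si](C(C)C)(C(C)C)C(C)C)cc2oc(-c3ccc(O[Si](C(C)C)(C(C)C)C(C)C)c(CC[C@H](C)CO[Si](C)(C)C(C)(C)C)c3)cc(=O)c2c1OC | intermediate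
23 | 3-lithio derivative of 22 (formed in the flask) | COc1c(O[Si](C(C)C)(C(C)C)C(C)C)cc2oc(-c3ccc(O[Si](C(C)C)(C(C)C)C(C)C)c(CC[C@H](C)CO[Si](C)(C)C(C)(C)C)c3)c([Li])c(=O)c2c1OC | intermediate
24 | lithium trimethoxyborate bonded through boron to C3 of the flavone (formed in the flask) | COc1c(O[Si](C(C)C)(C(C)C)C(C)C)cc2oc(-c3ccc(O[Si](C(C)C)(C(C)C)C(C)C)c(CC[C@H](C)CO[Si](C)(C)C(C)(C)C)c3)c([B-](OC)(OC)OC)c(=O)c2c1OC.[Li+] | intermediate
25 | 2-[3-[(3S)-4-(tert-butyldimethylsilyloxy)-3-methylbutyl]-4-(triisopropylsilyloxy)phenyl]-3-hydroxy-5,6-dimethoxy-7-(triisopropylsilyloxy)-4H-chromen-4-one | COc1c(O[Si](C(C)C)(C(C)C)C(C)C)cc2oc(-c3ccc(O[Si](C(C)C)(C(C)C)C(C)C)c(CC[C@H](C)CO[Si](C)(C)C(C)(C)C)c3)c(O)c(=O)c2c1OC | intermediate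
26 | 3,7-dihydroxy-2-[4-hydroxy-3-[(3S)-4-hydroxy-3-methylbutyl]phenyl]-5,6-dimethoxy-4H-chromen-4-one (CNP0253239.1) | COc1c(O)cc2oc(-c3ccc(O)c(CC[C@H](C)CO)c3)c(O)c(=O)c2c1OC | target

## Step count and risks

Total step count: 15.

Longest linear sequence: 9 steps, from 9 through steps 6, 7, 8, 10, 11, 12, 13, 14 and 15.

**Step 13 (highest risk).**
- Oxidative addition into a C–I bond flanked by two oxygen substituents on a very electron-rich ring may be slow.
- The aroylpalladium species may be captured by the amine solvent instead of the alkyne.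
- Alkynylation may run ahead of CO insertion.
- Some closure may leak into the 5-exo mode.
- The O7 silyl group may be lost in hot amine.

The fallback brings in C4 as a formyl carbon by polar chemistry instead of as CO. It sets out from 5 and 18. Aryllithium 6 is generated as in step 4 and quenched with DMF to give 2,3-dimethoxy-6-(methoxymethoxy)-4-(triisopropylsilyloxy)benzaldehyde F1. HCl in MeOH removes the MOM group before any TBS ether is present and gives 6-hydroxy-2,3-dimethoxy-4-(triisopropylsilyloxy)benzaldehyde F2. The phenol of F2 is deprotonated with n-BuLi, and the lithium acetylide of 18 (n-BuLi, THF, −78 °C) is added. This should give the propargylic alcohol 1-[6-hydroxy-2,3-dimethoxy-4-(triisopropylsilyloxy)phenyl]-3-arylprop-2-yn-1-ol F3 as both carbinol epimers, which is of no consequence. MnO2 in CH2Cl2 oxidises it to ynone 20, now isolated, and warming 20 in Et2NH/EtOH carries it through 21 to 22, where the route is rejoined.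

**Step 14.**
- Deprotonation at C3 may be incomplete.
- The lithiated pyranone may fragment or add to unreacted flavone on warming.
- The boron intermediate may lose boron by protonation before it is oxidised.

The fallback uses electrophilic oxygen transfer to the C2=C3 bond instead of deprotonation. It sets out from 22. Dimethyldioxirane in acetone/CH2Cl2 at 0 °C should epoxidise the enol-ether double bond to the flavone 2,3-epoxide F4, from either face and without consequence. On contact with a trace of p-TsOH or with silica gel, F4 opens at the acetal-like C2 and loses the C3 proton. This rejoins the route at 25.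

**Step 10.**
- Transmetalation next to the bulky OTIPS group may be slow, which gives room for beta-hydride elimination and protodeboronation.
- Some insertion into the C–Br bond may occur.
- The aqueous base may cause desilylation.

The fallback uses a slim sp-carbon nucleophile followed by saturation instead of an sp3 boron partner. It sets out from 11 and 14. Aldehyde 11 is homologated with the Ohira–Bestmann reagent (K2CO3, MeOH, 0 °C) to tert-butyl(dimethyl){[(2S)-2-methylbut-3-yn-1-yl]oxy}silane F5. Sonogashira coupling with 14 at room temperature (PdCl2(PPh3)2, CuI, Et3N) should engage only the C–I bond and give [4-bromo-2-[(3S)-4-(tert-butyldimethylsilyloxy)-3-methylbut-1-yn-1-yl]phenoxy]triisopropylsilane F6. Diimide, generated from 2-nitrobenzenesulfonylhydrazide and Et3N, saturates the triple bond without touching the C–Br bond. This rejoins the route at 16.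

## Further compounds

F1 | step 13 | 2,3-dimethoxy-6-(methoxymethoxy)-4-(triisopropylsilyloxy)benzaldehyde | COCOc1cc(O[Si](C(C)C)(C(C)C)C(C)C)c(OC)c(OC)c1C=O
F2 | step 13 | 6-hydroxy-2,3-dimethoxy-4-(triisopropylsilyloxy)benzaldehyde | COc1c(O[Si](C(C)C)(C(C)C)C(C)C)cc(O)c(C=O)c1OC
F3 | step 13 | 1-[6-hydroxy-2,3-dimethoxy-4-(triisopropylsilyloxy)phenyl]-3-[3-[(3S)-4-(tert-butyldimethylsilyloxy)-3-methylbutyl]-4-(triisopropylsilyloxy)phenyl]prop-2-yn-1-ol (both carbinol epimers) | COc1c(O[Si](C(C)C)(C(C)C)C(C)C)cc(O)c(C(O)C#Cc2ccc(O[Si](C(C)C)(C(C)C)C(C)C)c(CC[C@H](C)CO[Si](C)(C)C(C)(C)C)c2)c1OC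
F4 | step 14 | 2,3-epoxide of flavone 22 (both faces) | COc1c(O[Si](C(C)C)(C(C)C)C(C)C)cc2OC3(c4ccc(O[Si](C(C)C)(C(C)C)C(C)C)c(CC[C@H](C)CO[Si](C)(C)C(C)(C)C)c4)OC3C(=O)c2c1OC
F5 | step 10 | tert-butyl(dimethyl){[(2S)-2-methylbut-3-yn-1-yl]oxy}silane | C#C[C@H](C)CO[Si](C)(C)C(C)(C)C
F6 | step 10 | [4-bromo-2-[(3S)-4-(tert-butyldimethylsilyloxy)-3-methylbut-1-yn-1-yl]phenoxy]triisopropylsilane | Brc1ccc(O[Si](C(C)C)(C(C)C)C(C)C)c(C#C[C@H](C)CO[Si](C)(C)C(C)(C)C)c1
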